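The constants used here were chosen freely, and the outcome is calculated.

The complex with four exchanged is the product, but step 6 turns it into the isomer of the product and back, so the question for each vessel is how much of this pair is still the product.

common to all: leaving ligand 0.0500 M
- grey: starting complex 0.050 M; incoming ligand 0.0550 M; time 1.0 h; a closed flask charged with all of it at once and left for 1.0 h
- ochre: starting complex 0.050 M; incoming ligand 0.0550 M; a single well-mixed tank run continuously and read at steady state, 1.0 h in it on average
- red: starting complex 0.050 M; incoming ligand 0.0550 M (fed, over 1.00 h); time 1.0 h; a stirred flask in which incoming ligand is dosed at a steady rate over 1.00 h without added volume, worked up at 1.0 h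
- violet: starting complex 0.050 M (fed, over 1.00 h); incoming ligand 0.0550 M; time 1.0 h; a stirred flask in which starting complex is dosed at a steady rate over 1.00 h without added volume, worked up at 1.0 h

* the set-up with the highest share of complex with four exchanged in all that became complex with four exchanged or isomer of the product, at the outlet or at the end ("none" if the first two lie within 2 percentage points) (grey / ochre / red / violet / none)
* share of complex with four exchanged in all that became complex with four exchanged or isomer of the product, at the outlet or at the end, grey
* share of complex with four exchanged in all that became complex with four exchanged or isomer of the product, at the outlet or at the end, ochre
* share of complex with four exchanged in all that became complex with four exchanged or isomer of the product, at the outlet or at the end, red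
* share of complex with four exchanged in all that became complex with four exchanged or isomer of the product, at the outlet or at the end, violet

- the stated concentrations are those of everything mixed, before any reaction; amounts are the same in each set-up
- the feed brings no volume worth counting
- run time (grey): 1.0 h

    starting complex + incoming ligand ⇌ leaving ligand + complex with one exchanged (K1 = 0.24, k1 = 1.4 M⁻¹ min⁻¹)
    complex with one exchanged + incoming ligand ⇌ leaving ligand + complex with two exchanged (K2 = 0.60, k2 = 0.30 M⁻¹ min⁻¹)
    complex with two exchanged + incoming ligand ⇌ leaving ligand + complex with three exchanged (K3 = 2.8, k3 = 1.1 M⁻¹ min⁻¹)
    complex with three exchanged + incoming ligand ⇌ leaving ligand + complex with four exchanged (K4 = 0.71, k4 = 0.48 M⁻¹ min⁻¹)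
    leaving ligand → by-product carried off (k5 = 1.2 min⁻¹)
    complex with four exchanged ⇌ isomer of the product (K6 = 0.57, k6 = 0.029 min⁻¹)

Setting the forward rate of step 6 equal to its back rate makes time drop out and leaves 63.7% of the pair as product; I call this the resting share, the thermodynamic-control value. With 0.029 min⁻¹ and 0.57, the pair relaxes towards it with a time of 12.5 min, shorter than the 1.0 h available, so I read a share above the resting share as a sign of recently made product. In the ochre tank, adding outflow to the back rate in the same division gives 70.0%. For grey, red and violet I give no figures; my ranking puts red first, where incoming ligand arrives over the whole 1.00 h.

The forecast names red as best, with 73.5% for grey, 70% for ochre, 85% for red and 76% for violet, on the ground that “Product made recently has not yet isomerised”.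

The simulation gives 72.7% for grey, 70.0% for ochre, 84.4% for red and 76.4% for violet, so red is best, as forecast. The lowest of these stands above the resting share.

The share in the red flask has not come to rest at 1.0 h: its 84.4% lies 21 percentage points above the resting share. The ochre tank is steady yet lies 6.3 points above the resting share, so its reading is a steady state and not an equilibrium of step 6. Left for 10.0 h, the red flask reads 63.7%, down 21 points and level with the resting share.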